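**Assumption:** positions are labelled with guaiane numbering (five-membered ring C1–C5 with ring-fusion atoms C1 and C5; seven-membered ring C1, C5–C10; methyls on C4 and C10, isopropyl on C7, oxygen on C8), and the same labels are used for the corresponding carbons of the acyclic precursors. The target is (5R,7R,8S).

## Retrosynthetic overview

1. Target 26 ⇐ phenol desilylation of 25 ⇐ Myers reductive 1,3-transposition of allylic alcohol 22 (sets C5–H and the C3=C4 alkene) ⇐ CBS reduction of dienone 21.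
2. Dienone 21 ⇐ acyclic allenyne ester 20 by rhodium-catalysed allenic Pauson–Khand cyclocarbonylation; the seven-membered ring (C1–C5 bond) and the five-membered ring (two C–CO bonds) close in this one step, and no ring exists before it.
3. Ester 20 ⇐ allenynol 12 + silyl-protected vanillic acid 18 (Yamaguchi); 18 comes from catechol in four steps.
4. Allenynol 12 ⇐ alcohol 6 + allenylmethyl acetate 10 by iridium-catalysed carbinol C–H homoallenylation (key C8–C9 bond and the C8 stereocentre).
5. Alcohol 6 ⇐ Evans alkylation of an isovaleryl imide with 1-bromobut-2-yne (C7 stereocentre); acetate 10 ⇐ copper-catalysed SN2′ methylation of 4-chlorobut-2-yn-1-ol.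

## Route

**Step 1**
Reactants: 1 3-methylbutanoyl chloride
Product: 2 (4R)-4-benzyl-3-(3-methylbutanoyl)-1,3-oxazolidin-2-one
Conditions: (R)-4-benzyl-1,3-oxazolidin-2-one, Et3N, DMAP (cat.), CH2Cl2, 0 °C to rt
Reagents that add atoms: (R)-4-benzyl-1,3-oxazolidin-2-one, O=C1N[C@H](Cc2ccccc2)CO1
Why: DMAP-catalysed N-acylation of the oxazolidinone by the acid chloride (nucleophilic acyl substitution) installs the recoverable chiral controller.

**Step 2**
Reactants: 2 (4R)-4-benzyl-3-(3-methylbutanoyl)-1,3-oxazolidin-2-one; 3 1-bromobut-2-yne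
Product: 5 (4R)-4-benzyl-3-[(2R)-2-(propan-2-yl)hex-4-ynoyl]-1,3-oxazolidin-2-one, via sodium enolate 4 (not isolated)
Conditions: NaN(SiMe3)2, THF, −78 °C; then 3, −78 to −40 °C
Reagents that add atoms: none
Why: Evans asymmetric alkylation, in which the chelated (Z)-enolate is attacked by the propargylic bromide on the face opposite the benzyl group, setting C7 as R.

**Step 3**
Reactants: 5 (4R)-4-benzyl-3-[(2R)-2-(propan-2-yl)hex-4-ynoyl]-1,3-oxazolidin-2-one
Product: 6 (2R)-2-(propan-2-yl)hex-4-yn-1-ol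
Conditions: LiBH4, MeOH (1 equiv), Et2O, 0 °C
Reagents that add atoms: none
Why: Reductive cleavage of the imide by borohydride (hydride attack on the exocyclic carbonyl and onward reduction to the carbinol in the same operation) releases the primary alcohol and the auxiliary without touching C7 or the alkyne.

**Step 4**
Reactants: 7 4-chlorobut-2-yn-1-ol
Product: 9 2-methylbuta-2,3-dien-1-ol, via magnesium alkoxide 8 (not isolated)
Conditions: MeMgBr (2.5 equiv), CuI (10 mol%), Et2O, −30 °C to rt; then H2O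
Reagents that add atoms: methylmagnesium bromide, C[Mg]Br
Why: Copper-catalysed SN2′ substitution of the propargylic chloride by the methyl Grignard reagent delivers methyl to the alkyne carbon next to the CH2O group and gives the 1,1-disubstituted allene.

**Step 5**
Reactants: 9 2-methylbuta-2,3-dien-1-ol
Product: 10 2-methylbuta-2,3-dien-1-yl acetate
Conditions: Ac2O, Et3N, DMAP (cat.), CH2Cl2, 0 °C
Reagents that add atoms: acetic anhydride, CC(=O)OC(C)=O
Why: Standard DMAP-catalysed O-acetylation turns the allenylmethyl alcohol into an ionisable ester.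

**Step 6**
Reactants: 6 (2R)-2-(propan-2-yl)hex-4-yn-1-ol; 10 2-methylbuta-2,3-dien-1-yl acetate
Product: 12 (5S,6R)-3-methyl-6-(propan-2-yl)deca-1,2-dien-8-yn-5-ol, via aldehyde 11 (not isolated)
Conditions: [Ir(cod)Cl]2 (2.5 mol%), (S)-SEGPHOS (5 mol%), 4-chloro-3-nitrobenzoic acid (10 mol%), Cs2CO3 (20 mol%), 10 (2 equiv), THF, 100 °C, sealed tube
Reagents that add atoms: none
Why: Proposed new method: iridium-catalysed transfer-hydrogenative carbonyl homoallenylation, in which the cyclometalated trivalent iridium C,O-benzoate dehydrogenates 6 to aldehyde 11 (carbinol C–H activation), the resulting monovalent iridium ionises 10 in SN2′ fashion to a σ-(3-methylbuta-1,3-dien-2-yl)iridium species, and this adds to 11 through a closed six-membered transition state at the former acetoxymethyl carbon to form the C8–C9 bond as the 1,1-disubstituted allene, with the ligand antipode chosen for Si-face attack (8S, catalyst control over the weak Felkin bias of C7); the closest known reaction types are iridium-catalysed enantioselective allylation and propargylation of primary alcohols with allyl acetate or propargyl chlorides, and the SE2′ addition of buta-1,3-dien-2-ylmagnesium halides to aldehydes that gives β-allenic alcohols.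

**Step 7**
Reactants: 13 benzene-1,2-diol (catechol)
Product: 14 2-methoxyphenol
Conditions: MeI (1.0 equiv), K2CO3, acetone, reflux
Reagents that add atoms: iodomethane, CI
Why: Williamson mono-O-methylation with one equivalent of electrophile; the monoether is separated from diether and catechol by base extraction and distillation.

**Step 8**
Reactants: 14 2-methoxyphenol
Product: 15 4-bromo-2-methoxyphenol
Conditions: NBS, MeCN, 0 °C
Reagents that add atoms: N-bromosuccinimide, O=C1CCC(=O)N1Br
Why: Electrophilic aromatic bromination goes para to the free hydroxyl, the stronger activating group.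

**Step 9**
Reactants: 15 4-bromo-2-methoxyphenol
Product: 16 (4-bromo-2-methoxyphenoxy)(tert-butyl)dimethylsilane
Conditions: TBSCl, imidazole, DMF, rt
Reagents that add atoms: tert-butyldimethylsilyl chloride, C[Si](C)(Cl)C(C)(C)C
Why: Imidazole-promoted silylation masks the phenol for the organolithium and esterification steps.

**Step 10**
Reactants: 16 (4-bromo-2-methoxyphenoxy)(tert-butyl)dimethylsilane
Product: 18 4-[(tert-butyldimethylsilyl)oxy]-3-methoxybenzoic acid, via aryllithium 17 (not isolated)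
Conditions: n-BuLi, THF, −78 °C; CO2; then 1 M HCl, 0 °C
Reagents that add atoms: carbon dioxide, O=C=O
Why: Bromine–lithium exchange followed by carboxylation of the aryllithium gives the protected vanillic acid.

**Step 11**
Reactants: 12 (5S,6R)-3-methyl-6-(propan-2-yl)deca-1,2-dien-8-yn-5-ol; 18 4-[(tert-butyldimethylsilyl)oxy]-3-methoxybenzoic acid
Product: 20 (5S,6R)-3-methyl-6-(propan-2-yl)deca-1,2-dien-8-yn-5-yl 4-[(tert-butyldimethylsilyl)oxy]-3-methoxybenzoate, via mixed anhydride 19 (not isolated)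
Conditions: 18, 2,4,6-trichlorobenzoyl chloride, Et3N, THF, rt; then 12, DMAP, toluene, rt to 40 °C
Reagents that add atoms: none
Why: Yamaguchi esterification acylates the hindered secondary alcohol at the less shielded carbonyl of the mixed anhydride with retention at C8.

**Step 12**
Reactants: 20 (5S,6R)-3-methyl-6-(propan-2-yl)deca-1,2-dien-8-yn-5-yl 4-[(tert-butyldimethylsilyl)oxy]-3-methoxybenzoate
Product: 21 (7R,8S)-3-oxoguaia-1(10),4-dien-8-yl 4-[(tert-butyldimethylsilyl)oxy]-3-methoxybenzoate
Conditions: [Rh(CO)2Cl]2 (5 mol%), CO (1 atm), toluene, 90 °C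
Reagents that add atoms: carbon monoxide, [C-]#[O+]
Why: Allenic Pauson–Khand reaction, in which monovalent rhodium couples the alkyne, the distal allene double bond and CO into the 4-alkylidene cyclopentenone, closing the seven-membered ring (C1–C5) and the five-membered ring together and leaving the C1=C10 tetrasubstituted alkene in place; no stereocentre is formed.

**Step 13**
Reactants: 21 (7R,8S)-3-oxoguaia-1(10),4-dien-8-yl 4-[(tert-butyldimethylsilyl)oxy]-3-methoxybenzoate
Product: 22 (3R,7R,8S)-3-hydroxyguaia-1(10),4-dien-8-yl 4-[(tert-butyldimethylsilyl)oxy]-3-methoxybenzoate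
Conditions: (S)-2-methyl-CBS-oxazaborolidine (0.5 equiv), BH3·SMe2, THF, −30 °C; MeOH quench
Reagents that add atoms: none
Why: Corey–Bakshi–Shibata 1,2-reduction under reagent control (α-methyl alkenyl branch as the large group, C2 methylene as the small group) gives the 3R alcohol, with the hydroxyl on the same face as the C8 oxygen.

**Step 14**
Reactants: 22 (3R,7R,8S)-3-hydroxyguaia-1(10),4-dien-8-yl 4-[(tert-butyldimethylsilyl)oxy]-3-methoxybenzoate
Product: 25 (5R,7R,8S)-guaia-1(10),3-dien-8-yl 4-[(tert-butyldimethylsilyl)oxy]-3-methoxybenzoate, via sulfonylhydrazide 23 (not isolated), via allylic diazene 24 (not isolated)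
Conditions: PPh3, DEAD, 2-nitrobenzenesulfonylhydrazide, N-methylmorpholine, −30 °C, then 23 °C
Reagents that add atoms: none
Why: Myers reductive 1,3-transposition, in which Mitsunobu displacement inverts C3, loss of sulfinic acid gives the diazene, and its retro-ene loss of N2 delivers hydrogen suprafacially to C5 on the face opposite the original hydroxyl, setting 5R and moving the alkene to C3=C4.

**Step 15**
Reactants: 25 (5R,7R,8S)-guaia-1(10),3-dien-8-yl 4-[(tert-butyldimethylsilyl)oxy]-3-methoxybenzoate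
Product: 26 (5R,7R,8S)-guaia-1(10),3-dien-8-yl 4-hydroxy-3-methoxybenzoate
Conditions: Bu4NF, AcOH, THF, 0 °C
Reagents that add atoms: none
Why: Buffered fluoride cleaves the aryl silyl ether without touching the ester or isomerising the skipped diene.

## Compound list

1 | 3-methylbutanoyl chloride | CC(C)CC(=O)Cl | starting material
2 | (4R)-4-benzyl-3-(3-methylbutanoyl)-1,3-oxazolidin-2-one | CC(C)CC(=O)N1[C@H](Cc2ccccc2)COC1=O | intermediate
3 | 1-bromobut-2-yne | CC#CCBr | starting material
4 | sodium (Z)-enolate of 2 | CC(C)/C=C(\[O-])N1[C@H](Cc2ccccc2)COC1=O.[Na+] | intermediate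
5 | (4R)-4-benzyl-3-[(2R)-2-(propan-2-yl)hex-4-ynoyl]-1,3-oxazolidin-2-one | CC#CC[C@H](C(C)C)C(=O)N1[C@H](Cc2ccccc2)COC1=O | intermediate
6 | (2R)-2-(propan-2-yl)hex-4-yn-1-ol | CC#CC[C@H](C(C)C)CO | intermediate
7 | 4-chlorobut-2-yn-1-ol | OCC#CCCl | starting material
8 | bromomagnesium 4-chlorobut-2-yn-1-olate | ClCC#CCO[Mg]Br | intermediate
9 | 2-methylbuta-2,3-dien-1-ol | C=C=C(C)CO | intermediate
10 | 2-methylbuta-2,3-dien-1-yl acetate | C=C=C(C)COC(C)=O | intermediate
11 | (2R)-2-(propan-2-yl)hex-4-ynal | CC#CC[C@H](C(C)C)C=O | intermediate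
12 | (5S,6R)-3-methyl-6-(propan-2-yl)deca-1,2-dien-8-yn-5-ol | CC#CC[C@H](C(C)C)[C@@H](O)CC(C)=C=C | intermediate
13 | benzene-1,2-diol (catechol) | Oc1ccccc1O | starting material
14 | 2-methoxyphenol | COc1ccccc1O | intermediate
15 | 4-bromo-2-methoxyphenol | COc1cc(Br)ccc1O | intermediate
16 | (4-bromo-2-methoxyphenoxy)(tert-butyl)dimethylsilane | COc1cc(Br)ccc1O[Si](C)(C)C(C)(C)C | intermediate
17 | {4-[(tert-butyldimethylsilyl)oxy]-3-methoxyphenyl}lithium | [Li]c1ccc(O[Si](C)(C)C(C)(C)C)c(OC)c1 | intermediate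
18 | 4-[(tert-butyldimethylsilyl)oxy]-3-methoxybenzoic acid | COc1cc(C(=O)O)ccc1O[Si](C)(C)C(C)(C)C | intermediate
19 | 4-[(tert-butyldimethylsilyl)oxy]-3-methoxybenzoic 2,4,6-trichlorobenzoic anhydride | COc1cc(C(=O)OC(=O)c2c(Cl)cc(Cl)cc2Cl)ccc1O[Si](C)(C)C(C)(C)C | intermediate
20 | (5S,6R)-3-methyl-6-(propan-2-yl)deca-1,2-dien-8-yn-5-yl 4-[(tert-butyldimethylsilyl)oxy]-3-methoxybenzoate | CC#CC[C@H](C(C)C)[C@@H](OC(=O)c1ccc(O[Si](C)(C)C(C)(C)C)c(OC)c1)CC(C)=C=C | intermediate
21 | (7R,8S)-3-oxoguaia-1(10),4-dien-8-yl 4-[(tert-butyldimethylsilyl)oxy]-3-methoxybenzoate | COc1cc(C(=O)O[C@H]2CC(C)=C3CC(=O)C(C)=C3C[C@@H]2C(C)C)ccc1O[Si](C)(C)C(C)(C)C | intermediate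
22 | (3R,7R,8S)-3-hydroxyguaia-1(10),4-dien-8-yl 4-[(tert-butyldimethylsilyl)oxy]-3-methoxybenzoate | COc1cc(C(=O)O[C@H]2CC(C)=C3C[C@@H](O)C(C)=C3C[C@@H]2C(C)C)ccc1O[Si](C)(C)C(C)(C)C | intermediate
23 | (3S,7R,8S)-3-[1-(2-nitrobenzenesulfonyl)hydrazinyl]guaia-1(10),4-dien-8-yl 4-[(tert-butyldimethylsilyl)oxy]-3-methoxybenzoate | COc1cc(C(=O)O[C@H]2CC(C)=C3C[C@H](N(N)S(=O)(=O)c4ccccc4[N+](=O)[O-])C(C)=C3C[C@@H]2C(C)C)ccc1O[Si](C)(C)C(C)(C)C | intermediate
24 | (3S,7R,8S)-3-diazenylguaia-1(10),4-dien-8-yl 4-[(tert-butyldimethylsilyl)oxy]-3-methoxybenzoate | COc1cc(C(=O)O[C@H]2CC(C)=C3C[C@H](N=N)C(C)=C3C[C@@H]2C(C)C)ccc1O[Si](C)(C)C(C)(C)C | intermediate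
25 | (5R,7R,8S)-guaia-1(10),3-dien-8-yl 4-[(tert-butyldimethylsilyl)oxy]-3-methoxybenzoate | COc1cc(C(=O)O[C@H]2CC(C)=C3CC=C(C)[C@H]3C[C@@H]2C(C)C)ccc1O[Si](C)(C)C(C)(C)C | intermediate
26 | (5R,7R,8S)-guaia-1(10),3-dien-8-yl 4-hydroxy-3-methoxybenzoate, i.e. (6S,7R,8aR)-1,4-dimethyl-7-(propan-2-yl)-3,5,6,7,8,8a-hexahydroazulen-6-yl vanillate | COc1cc(C(=O)O[C@H]2CC(C)=C3CC=C(C)[C@H]3C[C@@H]2C(C)C)ccc1O | target

## Step count and risks

Total step count: 15.
Longest linear sequence: 9 steps (1 → 2 → 5 → 6 → 12 → 20 → 21 → 22 → 25 → 26; the branch from catechol 13 is equally long, the branch from 7 is 8 steps).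

**Step 6 (proposed new homoallenylation).** Four things can go wrong. The dienyl-iridium species may add through its other σ-form and give the isomeric 2-(1,3-dienyl) carbinol. Iridium hydride may hydrometalate the allene of 10 or of 12, or the internal alkyne of 6. Catalyst control may not override the substrate's Felkin preference for the C8 epimer. The transient α-branched aldehyde 11 may epimerise at C7 if it accumulates.

Fallback with known chemistry, setting out from 6 and returning at 12: Dess–Martin oxidation of 6 gives aldehyde 11, here isolated. Chiral phosphoric acid catalysed propargylation of 11 with allenylboronic acid pinacol ester (TRIP antipode chosen for Si-face addition) gives (4S,5R)-5-(propan-2-yl)nona-1,7-diyn-4-ol F1. TBSOTf and 2,6-lutidine then give tert-butyl(dimethyl){[(4S,5R)-5-(propan-2-yl)nona-1,7-diyn-4-yl]oxy}silane F2. Deprotonation of the terminal alkyne with n-BuLi and addition to paraformaldehyde gives (5S,6R)-5-[(tert-butyldimethylsilyl)oxy]-6-(propan-2-yl)deca-2,8-diyn-1-ol F3. MsCl and Et3N give (5S,6R)-5-[(tert-butyldimethylsilyl)oxy]-6-(propan-2-yl)deca-2,8-diyn-1-yl methanesulfonate F4. SN2′ methylation with MeMgBr and CuBr·SMe2 gives tert-butyl(dimethyl){[(5S,6R)-3-methyl-6-(propan-2-yl)deca-1,2-dien-8-yn-5-yl]oxy}silane F5, and Bu4NF releases 12.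

**Step 12 (allenic Pauson–Khand to the seven-membered ring).** The aryl ester and aryl silyl ether may slow the cyclocarbonylation or decompose at 90 °C, and competing cycloisomerisation of the allenyne is possible.

Fallback, setting out from 12 and returning at 21, moves the esterification after ring formation and cyclises a simple silyl ether: Et3SiCl and imidazole give triethyl{[(5S,6R)-3-methyl-6-(propan-2-yl)deca-1,2-dien-8-yn-5-yl]oxy}silane F6. [Rh(CO)2Cl]2 under CO then gives (7R,8S)-8-[(triethylsilyl)oxy]guaia-1(10),4-dien-3-one F7. HF·pyridine gives (7R,8S)-8-hydroxyguaia-1(10),4-dien-3-one F8, and Yamaguchi esterification with 18 (through 19) gives 21.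

**Step 14 (Myers transposition on a dienylic alcohol).** The activated C3 oxygen sits on a pentadienyl system, so ionisation, SN2′ attack or elimination to a fulvene can compete with clean inversion.

Fallback, setting out from 22 and returning at 25: formic acetic anhydride and pyridine give (3R,7R,8S)-3-(formyloxy)guaia-1(10),4-dien-8-yl 4-[(tert-butyldimethylsilyl)oxy]-3-methoxybenzoate F9. Tsuji-type hydrogenolysis with Pd(OAc)2 and PBu3 in THF then gives 25. Zerovalent palladium ionises the formate with inversion, and the palladium hydride formed by loss of CO2 delivers hydrogen to C5 from the face opposite the original oxygen, the same stereochemical outcome as the diazene route; hydride delivery to C3 or C10 instead of C5 is the regiochemical risk of this alternative.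

## Further compounds

F1 | step 6 | (4S,5R)-5-(propan-2-yl)nona-1,7-diyn-4-ol | CC#CC[C@H](C(C)C)[C@@H](O)CC#C
F2 | step 6 | tert-butyl(dimethyl){[(4S,5R)-5-(propan-2-yl)nona-1,7-diyn-4-yl]oxy}silane | CC#CC[C@H](C(C)C)[C@@H](O[Si](C)(C)C(C)(C)C)CC#C
F3 | step 6 | (5S,6R)-5-[(tert-butyldimethylsilyl)oxy]-6-(propan-2-yl)deca-2,8-diyn-1-ol | CC#CC[C@H](C(C)C)[C@@H](O[Si](C)(C)C(C)(C)C)CC#CCO
F4 | step 6 | (5S,6R)-5-[(tert-butyldimethylsilyl)oxy]-6-(propan-2-yl)deca-2,8-diyn-1-yl methanesulfonate | CC#CC[C@H](C(C)C)[C@@H](O[Si](C)(C)C(C)(C)C)CC#CCOS(C)(=O)=O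
F5 | step 6 | tert-butyl(dimethyl){[(5S,6R)-3-methyl-6-(propan-2-yl)deca-1,2-dien-8-yn-5-yl]oxy}silane | CC#CC[C@H](C(C)C)[C@@H](O[Si](C)(C)C(C)(C)C)CC(C)=C=C
F6 | step 12 | triethyl{[(5S,6R)-3-methyl-6-(propan-2-yl)deca-1,2-dien-8-yn-5-yl]oxy}silane | CC#CC[C@H](C(C)C)[C@@H](O[Si](CC)(CC)CC)CC(C)=C=C
F7 | step 12 | (7R,8S)-8-[(triethylsilyl)oxy]guaia-1(10),4-dien-3-one | CC[Si](CC)(CC)O[C@H]1CC(C)=C2CC(=O)C(C)=C2C[C@@H]1C(C)C
F8 | step 12 | (7R,8S)-8-hydroxyguaia-1(10),4-dien-3-one | O[C@H]1CC(C)=C2CC(=O)C(C)=C2C[C@@H]1C(C)C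
F9 | step 14 | (3R,7R,8S)-3-(formyloxy)guaia-1(10),4-dien-8-yl 4-[(tert-butyldimethylsilyl)oxy]-3-methoxybenzoate | COc1cc(C(=O)O[C@H]2CC(C)=C3C[C@@H](OC=O)C(C)=C3C[C@@H]2C(C)C)ccc1O[Si](C)(C)C(C)(C)C
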